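**Remark on the chemistry:** the target has no stereocentre and no stereogenic double bond, so no enantiomer has to be controlled. Intermediate 17 carries one stereocentre, which becomes aromatic C8, and is used as the racemate.

## Retrosynthetic overview

1. Target 20 ⇐ its 3'-O-MOM ether 19 by acetal cleavage.
2. Ring A of 19 (C4a, C5, C6, C7, C8, C8a, with 5-OH, 7-OH and the C8 prenyl group) is a folded triketide hung on C2/C3 of a finished 2-aryl-4-pyranone. It is opened at C5–C6 to keto ester 17, in which C8 is already bonded to C8a–O1, so 8- versus 6-prenylation never arises.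
3. 17 ⇐ acetonylpyranone 15 + prenyl bromide 16 (C-alkylation) ⇐ 2-methylpyranone 13 (lateral acetylation).
4. Ring C: pyranone 13 ⇐ methyl acetoacetate 10 + arylpropiolic acid 9 (C-acylation, then 6-endo-dig oxa-Michael closure).
5. 9 ⇐ chromene aldehyde 6 (Corey–Fuchs, CO2) ⇐ 1 + 2 (propargyl ether, Claisen). Ring order: chromene pyran ring, then ring C, then ring A.

Key step: step 9

## Route

Step 1
Reactants: 1 3,4-dihydroxybenzaldehyde; 2 3-chloro-3-methylbut-1-yne
Product: 3 3-hydroxy-4-[(2-methylbut-3-yn-2-yl)oxy]benzaldehyde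
Conditions: 2 (1.3 equiv), DBU (1.1 equiv), CuCl2·2H2O (1 mol%), MeCN, Ar, 0 °C → rt
Reagents that add atoms: none
Why: The 4-OH para to the formyl group is the more acidic phenol, so one equivalent of amidine base should give only that phenoxide, which is O-alkylated by the copper-activated tertiary propargylic chloride (copper-catalysed propargylic etherification of a phenol).

Step 2
Reactants: 3 3-hydroxy-4-[(2-methylbut-3-yn-2-yl)oxy]benzaldehyde
Product: 4 3-(methoxymethoxy)-4-[(2-methylbut-3-yn-2-yl)oxy]benzaldehyde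
Conditions: MOMCl (1.3 equiv), i-Pr2NEt (1.5 equiv), CH2Cl2, 0 °C → rt
Reagents that add atoms: chloromethyl methyl ether, COCCl
Why: Standard MOM etherification of the remaining phenol gives a base-stable acetal that should survive every organometallic and enolate step and come off under mild acid at the end.

Step 3
Reactants: 4 3-(methoxymethoxy)-4-[(2-methylbut-3-yn-2-yl)oxy]benzaldehyde
Product: 6 8-(methoxymethoxy)-2,2-dimethyl-2H-chromene-6-carbaldehyde, via allenylphenol 5 (not isolated)
Conditions: PhNEt2, 180 °C, Ar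
Reagents that add atoms: none
Why: Aryl propargyl ether Claisen rearrangement can only end at the free ortho position C5 (C3 is blocked by OMOM); tautomerisation to 5, 1,5-H shift and oxa-6π electrocyclisation then give the 2,2-dimethylchromene, and the basic solvent protects the acetal.

Step 4
Reactants: 6 8-(methoxymethoxy)-2,2-dimethyl-2H-chromene-6-carbaldehyde
Product: 7 6-(2,2-dibromoethenyl)-8-(methoxymethoxy)-2,2-dimethyl-2H-chromene
Conditions: CBr4 (2 equiv), PPh3 (4 equiv), Et3N (2 equiv), CH2Cl2, 0 °C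
Reagents that add atoms: carbon tetrabromide, BrC(Br)(Br)Br
Why: First stage of the Corey–Fuchs sequence (Wittig-type dibromo-olefination of an aryl aldehyde), with triethylamine buffering the HBr formed so that the MOM ether and the chromene are not touched.

Step 5
Reactants: 7 6-(2,2-dibromoethenyl)-8-(methoxymethoxy)-2,2-dimethyl-2H-chromene
Product: 9 3-[8-(methoxymethoxy)-2,2-dimethyl-2H-chromen-6-yl]prop-2-ynoic acid, via lithium acetylide 8 (not isolated)
Conditions: n-BuLi (2.2 equiv), THF, −78 °C; CO2 (g), −78 → 0 °C; aq. citric acid (pH 3–4), 0 °C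
Reagents that add atoms: carbon dioxide, O=C=O
Why: Second stage of the Corey–Fuchs sequence: Li/Br exchange and Fritsch–Buttenberg–Wiechell rearrangement give acetylide 8, which is carboxylated by CO2, and the weakly acidic work-up spares the aryl MOM ether.

Step 6
Reactants: 9 3-[8-(methoxymethoxy)-2,2-dimethyl-2H-chromen-6-yl]prop-2-ynoic acid; 10 methyl acetoacetate
Product: 13 methyl 6-[8-(methoxymethoxy)-2,2-dimethyl-2H-chromen-6-yl]-2-methyl-4-oxo-4H-pyran-3-carboxylate, via acid chloride 11 (not isolated), via C-acylated ynone 12 (not isolated)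
Conditions: (i) 1-chloro-N,N,2-trimethylprop-1-en-1-amine (1.1 equiv), CH2Cl2, 0 °C → rt; (ii) 10 (1.2 equiv), MgCl2 (1.2 equiv), pyridine (2.4 equiv), CH2Cl2, 0 °C → rt; (iii) DMAP (0.2 equiv), rt
Reagents that add atoms: none
Why: The chloroenamine makes the acid chloride without free HCl, MgCl2/pyridine soft enolisation directs acylation of the β-keto ester to carbon, and the acetyl enol oxygen of 12 adds to the ynone β-carbon (6-endo-dig oxa-Michael, assisted by DMAP addition–elimination) to give the γ-pyrone with methyl at C2 and ester at C3 by construction.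

Step 7
Reactants: 13 methyl 6-[8-(methoxymethoxy)-2,2-dimethyl-2H-chromen-6-yl]-2-methyl-4-oxo-4H-pyran-3-carboxylate
Product: 15 methyl 6-[8-(methoxymethoxy)-2,2-dimethyl-2H-chromen-6-yl]-4-oxo-2-(2-oxopropyl)-4H-pyran-3-carboxylate, via lithium hemiaminal adduct 14 (not isolated)
Conditions: LiHMDS (2.2 equiv), THF, −78 °C; MeC(O)N(OMe)Me (1.5 equiv), −78 → −20 °C; sat. aq. NH4Cl, −20 °C
Reagents that add atoms: N-methoxy-N-methylacetamide, CON(C)C(C)=O
Why: The 2-methyl group is vinylogous to both the C4 ketone and the C3 ester, so a hindered amide base should deprotonate it laterally, and the extended enolate is C-acylated by the N-methoxy-N-methylamide (lateral acylation of a 2-methyl-4-pyranone), with chelated adduct 14 holding back the ketone until work-up so that neither a second acylation nor early ring closure can occur.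

Step 8
Reactants: 15 methyl 6-[8-(methoxymethoxy)-2,2-dimethyl-2H-chromen-6-yl]-4-oxo-2-(2-oxopropyl)-4H-pyran-3-carboxylate; 16 prenyl bromide (1-bromo-3-methylbut-2-ene)
Product: 17 methyl 6-[8-(methoxymethoxy)-2,2-dimethyl-2H-chromen-6-yl]-2-(6-methyl-2-oxohept-5-en-3-yl)-4-oxo-4H-pyran-3-carboxylate (racemic)
Conditions: 16 (1.1 equiv), K2CO3 (1.5 equiv), acetone, 0 °C → rt
Reagents that add atoms: none
Why: The methylene between the ketone and the pyranone is a β-dicarbonyl-type acid whose soft enolate should be C-alkylated by the allylic bromide under carbonate, a base too weak to form the methyl enolate needed for ring closure; the new stereocentre is formed racemic and is erased in step 9.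

Step 9
Reactants: 17 methyl 6-[8-(methoxymethoxy)-2,2-dimethyl-2H-chromen-6-yl]-2-(6-methyl-2-oxohept-5-en-3-yl)-4-oxo-4H-pyran-3-carboxylate (racemic)
Product: 19 5,7-dihydroxy-2-[8-(methoxymethoxy)-2,2-dimethyl-2H-chromen-6-yl]-8-(3-methylbut-2-en-1-yl)-4H-chromen-4-one, via cyclic dione tautomer 18 (not isolated)
Conditions: LDA (3.3 equiv), THF, −78 → 0 °C; sat. aq. NH4Cl
Reagents that add atoms: none
Why: Proposed new method: LDA should first remove the acidic methine proton between the ketone and the pyranone and then a methyl proton, giving a β-diketone-type dianion whose terminal CH2 is the only carbon nucleophile within reach of the C3 ester; it adds to the ester carbonyl, methoxide leaves, and dione 18 enolises twice under the remaining base to the aromatic 5,7-dihydroxy ring. The closest known reaction types are the acylation of β-diketone dianions by esters, the biomimetic Claisen cyclisation of triketo esters to acylphloroglucinols and the Dieckmann-type closure of 2-acetonylbenzoates to 1,3-naphthalenediols, whereas closure onto a 4-pyranone-3-carboxylate to build a flavone A ring is not an established reaction. Ring A closes in a 6-(enolendo)-exo-trig mode (new bond C5–C6), with nucleophile and ester held cis on the pyranone C2=C3 bond. No stereocentre is formed, and the racemic centre of 17 becomes aromatic C8. The step needs methyl-enolate over methine-enolate reactivity and C- over O-acylation: the methine carbon could only close a four-membered ring, and O-acylation to the enol lactone is reopened by the methoxide set free, whereas aromatisation withdraws the C-acylated product irreversibly. The place of the prenyl group next to O1 needs no control, because the C8–C8a bond already exists in 17.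

Step 10
Reactants: 19 5,7-dihydroxy-2-[8-(methoxymethoxy)-2,2-dimethyl-2H-chromen-6-yl]-8-(3-methylbut-2-en-1-yl)-4H-chromen-4-one
Product: 20 5,7-dihydroxy-2-(8-hydroxy-2,2-dimethyl-2H-chromen-6-yl)-8-(3-methylbut-2-en-1-yl)-4H-chromen-4-one
Conditions: HCl (3 M aq.), MeOH–THF, 40 °C
Reagents that add atoms: none
Why: Acid-catalysed acetal exchange with methanol removes the single aryl MOM ether under conditions that should be too mild to add the 7-OH across the prenyl double bond or to hydrate the chromene.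

## Compound list

1 | 3,4-dihydroxybenzaldehyde | O=Cc1ccc(O)c(O)c1 | starting material
2 | 3-chloro-3-methylbut-1-yne | C#CC(C)(C)Cl | starting material
3 | 3-hydroxy-4-[(2-methylbut-3-yn-2-yl)oxy]benzaldehyde | O=Cc1ccc(OC(C)(C)C#C)c(O)c1 | intermediate
4 | 3-(methoxymethoxy)-4-[(2-methylbut-3-yn-2-yl)oxy]benzaldehyde | O=Cc1ccc(OC(C)(C)C#C)c(OCOC)c1 | intermediate
5 | 4-hydroxy-3-(methoxymethoxy)-5-(3-methylbuta-1,2-dien-1-yl)benzaldehyde | O=Cc1cc(OCOC)c(O)c(C=C=C(C)C)c1 | intermediate (not isolated)
6 | 8-(methoxymethoxy)-2,2-dimethyl-2H-chromene-6-carbaldehyde | O=Cc1cc(OCOC)c2c(c1)C=CC(C)(C)O2 | intermediate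
7 | 6-(2,2-dibromoethenyl)-8-(methoxymethoxy)-2,2-dimethyl-2H-chromene | BrC(Br)=Cc1cc(OCOC)c2c(c1)C=CC(C)(C)O2 | intermediate
8 | lithium [8-(methoxymethoxy)-2,2-dimethyl-2H-chromen-6-yl]acetylide | [Li]C#Cc1cc(OCOC)c2c(c1)C=CC(C)(C)O2 | intermediate (not isolated)
9 | 3-[8-(methoxymethoxy)-2,2-dimethyl-2H-chromen-6-yl]prop-2-ynoic acid | OC(=O)C#Cc1cc(OCOC)c2c(c1)C=CC(C)(C)O2 | intermediate
10 | methyl acetoacetate | COC(=O)CC(C)=O | starting material
11 | 3-[8-(methoxymethoxy)-2,2-dimethyl-2H-chromen-6-yl]prop-2-ynoyl chloride | ClC(=O)C#Cc1cc(OCOC)c2c(c1)C=CC(C)(C)O2 | intermediate (not isolated)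
12 | methyl 2-acetyl-5-[8-(methoxymethoxy)-2,2-dimethyl-2H-chromen-6-yl]-3-oxopent-4-ynoate | COC(=O)C(C(C)=O)C(=O)C#Cc1cc(OCOC)c2c(c1)C=CC(C)(C)O2 | intermediate (not isolated)
13 | methyl 6-[8-(methoxymethoxy)-2,2-dimethyl-2H-chromen-6-yl]-2-methyl-4-oxo-4H-pyran-3-carboxylate | COC(=O)C1=C(C)OC(=CC1=O)c1cc(OCOC)c2c(c1)C=CC(C)(C)O2 | intermediate
14 | methyl 2-{2-(lithiooxy)-2-[methoxy(methyl)amino]propyl}-6-[8-(methoxymethoxy)-2,2-dimethyl-2H-chromen-6-yl]-4-oxo-4H-pyran-3-carboxylate (racemic) | COC(=O)C1=C(CC(C)(O[Li])N(C)OC)OC(=CC1=O)c1cc(OCOC)c2c(c1)C=CC(C)(C)O2 | intermediate (not isolated)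
15 | methyl 6-[8-(methoxymethoxy)-2,2-dimethyl-2H-chromen-6-yl]-4-oxo-2-(2-oxopropyl)-4H-pyran-3-carboxylate | COC(=O)C1=C(CC(C)=O)OC(=CC1=O)c1cc(OCOC)c2c(c1)C=CC(C)(C)O2 | intermediate
16 | prenyl bromide (1-bromo-3-methylbut-2-ene) | CC(C)=CCBr | starting material
17 | methyl 6-[8-(methoxymethoxy)-2,2-dimethyl-2H-chromen-6-yl]-2-(6-methyl-2-oxohept-5-en-3-yl)-4-oxo-4H-pyran-3-carboxylate (racemic) | COC(=O)C1=C(C(CC=C(C)C)C(C)=O)OC(=CC1=O)c1cc(OCOC)c2c(c1)C=CC(C)(C)O2 | intermediate
18 | 2-[8-(methoxymethoxy)-2,2-dimethyl-2H-chromen-6-yl]-8-(3-methylbut-2-en-1-yl)-4H-chromene-4,5,7(6H,8H)-trione (racemic) | CC(C)=CCC1C(=O)CC(=O)C2=C1OC(=CC2=O)c1cc(OCOC)c3c(c1)C=CC(C)(C)O3 | intermediate (not isolated)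
19 | 5,7-dihydroxy-2-[8-(methoxymethoxy)-2,2-dimethyl-2H-chromen-6-yl]-8-(3-methylbut-2-en-1-yl)-4H-chromen-4-one | CC(C)=CCc1c(O)cc(O)c2c(=O)cc(-c3cc(OCOC)c4c(c3)C=CC(C)(C)O4)oc12 | intermediate
20 | 5,7-dihydroxy-2-(8-hydroxy-2,2-dimethyl-2H-chromen-6-yl)-8-(3-methylbut-2-en-1-yl)-4H-chromen-4-one | CC(C)=CCc1c(O)cc(O)c2c(=O)cc(-c3cc(O)c4c(c3)C=CC(C)(C)O4)oc12 | target

## Step count and risks

Total step count: 10. Longest linear sequence: 10 steps (1 → 20); compounds 2, 10 and 16 enter as purchased materials.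

**Step 9 (key step, proposed new method).** The dianion may fail to close on carbon. The methyl group may not be deprotonated beside the stabilised methine enolate, the enolate oxygen may acylate instead (enol lactone), the delocalised anion may sit in a geometry that keeps the ketone away from the ester, or the base may open the pyranone. The fallback uses known chemistry: ring A is brought in ready-made and the prenyl group is moved to C8 by a para-Claisen–Cope shift. It sets out from aldehyde 6 and returns to the route at target 20.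
- 2,4,6-Trihydroxyacetophenone is protected at the unchelated 4-OH (MOMCl 1.05 equiv, i-Pr2NEt, CH2Cl2, 0 °C) to give 1-[2,6-dihydroxy-4-(methoxymethoxy)phenyl]ethan-1-one F1.
- Claisen–Schmidt condensation of F1 with 6 (KOH, EtOH–H2O, rt) should give the chalcone (E)-1-[2,6-dihydroxy-4-(methoxymethoxy)phenyl]-3-[8-(methoxymethoxy)-2,2-dimethyl-2H-chromen-6-yl]prop-2-en-1-one F2.
- Oxidative cyclisation (cat. I2, DMSO, 110 °C) should give 5-hydroxy-7-(methoxymethoxy)-2-[8-(methoxymethoxy)-2,2-dimethyl-2H-chromen-6-yl]-4H-chromen-4-one F3.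
- The chelated 5-OH is O-alkylated with 16 (K2CO3, DMF, 60 °C) to give 7-(methoxymethoxy)-2-[8-(methoxymethoxy)-2,2-dimethyl-2H-chromen-6-yl]-5-[(3-methylbut-2-en-1-yl)oxy]-4H-chromen-4-one F4.
- Eu(fod)3 (cat., CHCl3, 60 °C) should take the prenyl group by ortho-Claisen shift to C6 and Cope shift on to C8, giving 5-hydroxy-7-(methoxymethoxy)-2-[8-(methoxymethoxy)-2,2-dimethyl-2H-chromen-6-yl]-8-(3-methylbut-2-en-1-yl)-4H-chromen-4-one F5.
- Both MOM ethers of F5 are removed under the conditions of step 10 to give 20.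

**Step 7.** Acyl transfer to the stabilised lateral anion may be slow, the lithium alkoxide of adduct 14 may close onto the neighbouring C3 ester as a lactone, or the amide base may attack the pyranone. The fallback avoids strong base and alkoxide intermediates. It sets out from 13 and returns at 15.
- The activated 2-methyl group is condensed with N,N-dimethylacetamide dimethyl acetal (toluene, 100 °C), as in a Leimgruber–Batcho enamine formation, to give the enamine methyl 2-[(1E)-2-(dimethylamino)prop-1-en-1-yl]-6-[8-(methoxymethoxy)-2,2-dimethyl-2H-chromen-6-yl]-4-oxo-4H-pyran-3-carboxylate F6.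
- F6 is hydrolysed with AcOH–H2O–THF at rt to ketone 15.

**Step 8.** The enolate of 15 may be alkylated on oxygen or twice on carbon, or 15 may close a ring onto the C3 ester before it is alkylated, which would give a prenyl-free flavone or an enol lactone. The fallback puts the prenyl group in before the acetyl group, so no unsubstituted acetonyl compound is ever formed. It sets out from acid 9 (with 10 and 16) and returns at 17.
- The dianion of 10 (NaH, then n-BuLi, THF, 0 °C) is alkylated at C4 with 16 to give methyl 7-methyl-3-oxooct-6-enoate F7 (γ-alkylation of an acetoacetate dianion).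
- The magnesium enolate of F7 (MgCl2, pyridine) is acylated with acid chloride 11, made from 9 as in step 6, to give methyl 5-[8-(methoxymethoxy)-2,2-dimethyl-2H-chromen-6-yl]-2-(5-methylhex-4-enoyl)-3-oxopent-4-ynoate F8.
- F8 closes (DMAP, rt) to methyl 6-[8-(methoxymethoxy)-2,2-dimethyl-2H-chromen-6-yl]-2-(4-methylpent-3-en-1-yl)-4-oxo-4H-pyran-3-carboxylate F9.
- Lateral deprotonation of F9 at the CH2 next to the ring (LiHMDS 2.2 equiv, THF, −78 °C) and acetylation with 1-acetylimidazole should give 17.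

## Further compounds

F1 | step 9 | 1-[2,6-dihydroxy-4-(methoxymethoxy)phenyl]ethan-1-one | CC(=O)c1c(O)cc(OCOC)cc1O
F2 | step 9 | (E)-1-[2,6-dihydroxy-4-(methoxymethoxy)phenyl]-3-[8-(methoxymethoxy)-2,2-dimethyl-2H-chromen-6-yl]prop-2-en-1-one | COCOc1cc(O)c(C(=O)/C=C/c2cc(OCOC)c3c(c2)C=CC(C)(C)O3)c(O)c1
F3 | step 9 | 5-hydroxy-7-(methoxymethoxy)-2-[8-(methoxymethoxy)-2,2-dimethyl-2H-chromen-6-yl]-4H-chromen-4-one | COCOc1cc(O)c2c(=O)cc(-c3cc(OCOC)c4c(c3)C=CC(C)(C)O4)oc2c1
F4 | step 9 | 7-(methoxymethoxy)-2-[8-(methoxymethoxy)-2,2-dimethyl-2H-chromen-6-yl]-5-[(3-methylbut-2-en-1-yl)oxy]-4H-chromen-4-one | COCOc1cc(OCC=C(C)C)c2c(=O)cc(-c3cc(OCOC)c4c(c3)C=CC(C)(C)O4)oc2c1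
F5 | step 9 | 5-hydroxy-7-(methoxymethoxy)-2-[8-(methoxymethoxy)-2,2-dimethyl-2H-chromen-6-yl]-8-(3-methylbut-2-en-1-yl)-4H-chromen-4-one | COCOc1cc(O)c2c(=O)cc(-c3cc(OCOC)c4c(c3)C=CC(C)(C)O4)oc2c1CC=C(C)C
F6 | step 7 | methyl 2-[(1E)-2-(dimethylamino)prop-1-en-1-yl]-6-[8-(methoxymethoxy)-2,2-dimethyl-2H-chromen-6-yl]-4-oxo-4H-pyran-3-carboxylate | COC(=O)C1=C(/C=C(\C)N(C)C)OC(=CC1=O)c1cc(OCOC)c2c(c1)C=CC(C)(C)O2
F7 | step 8 | methyl 7-methyl-3-oxooct-6-enoate | COC(=O)CC(=O)CCC=C(C)C
F8 | step 8 | methyl 5-[8-(methoxymethoxy)-2,2-dimethyl-2H-chromen-6-yl]-2-(5-methylhex-4-enoyl)-3-oxopent-4-ynoate | COC(=O)C(C(=O)CCC=C(C)C)C(=O)C#Cc1cc(OCOC)c2c(c1)C=CC(C)(C)O2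
F9 | step 8 | methyl 6-[8-(methoxymethoxy)-2,2-dimethyl-2H-chromen-6-yl]-2-(4-methylpent-3-en-1-yl)-4-oxo-4H-pyran-3-carboxylate | COC(=O)C1=C(CCC=C(C)C)OC(=CC1=O)c1cc(OCOC)c2c(c1)C=CC(C)(C)O2
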